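**Retrosynthetic overview**
- Target 29 is the tris-benzyl ether 28 after global hydrogenolysis. 28 is the aromatised form of an aldol condensation product between a cyclohexenone (future ring A) and a benzaldehyde (ring B).
- Key C–C bond (ring A carbon to the CH2 bridge): intermolecular lithium-enolate aldol of vinylogous ester 13 with aldehyde 23, then dehydration and exo-to-endo isomerisation to the phenol.
- 13 comes from dione 12, made by Michael addition of dimethyl malonate to enone 7 and Claisen ring closure; 7 comes from eugenol.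
- 23 comes from 3,5-dimethoxybenzyl bromide and O-benzylvanillin (HWE, hydrogenation), then ortho-lithiation/formylation, chelation-controlled mono-demethylation and benzylation.
- Ring order: ring B and both guaiacyl rings are bought as arenes; ring A is closed as a carbocycle in step 5 and aromatised last, in step 15.

Assumption: the target SMILES has no stereogenic element, so the route delivers the one achiral compound shown; stereocentres that exist only in intermediates are carried as racemates or diastereomer mixtures and are erased on aromatisation.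

**Route**

Step 1
Reactants: 1 eugenol (2-methoxy-4-(prop-2-en-1-yl)phenol)
Product: 2 1-(benzyloxy)-2-methoxy-4-(prop-2-en-1-yl)benzene
Conditions: BnBr (1.1 equiv), K2CO3, acetone, reflux
Reagents that add atoms: benzyl bromide, BrCc1ccccc1
Why: Williamson ether synthesis on the only acidic site gives a phenol protecting group that survives every later basic, organometallic and Lewis-acid-free step and is removed by hydrogenolysis at the end.

Step 2
Reactants: 2 1-(benzyloxy)-2-methoxy-4-(prop-2-en-1-yl)benzene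
Product: 4 3-[4-(benzyloxy)-3-methoxyphenyl]propan-1-ol, via alkylborane 3 (not isolated)
Conditions: 9-BBN (1.2 equiv), THF, 0 °C to rt; then 3 M NaOH, 30% H2O2, 0 °C to rt
Reagents that add atoms: hydrogen peroxide, OO
Why: Brown hydroboration–oxidation with the bulky 9-BBN places boron on the terminal carbon of the allyl group, so oxidation gives the primary alcohol only.

Step 3
Reactants: 4 3-[4-(benzyloxy)-3-methoxyphenyl]propan-1-ol
Product: 5 3-[4-(benzyloxy)-3-methoxyphenyl]propanal
Conditions: TEMPO (10 mol %), PhI(OAc)2 (1.1 equiv), CH2Cl2, rt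
Reagents that add atoms: none
Why: TEMPO-catalysed oxoammonium oxidation stops cleanly at the aldehyde and leaves the electron-rich arene and the benzyl ether untouched.

Step 4
Reactants: 5 3-[4-(benzyloxy)-3-methoxyphenyl]propanal; 6 1-(triphenyl-λ5-phosphanylidene)propan-2-one
Product: 7 (3E)-6-[4-(benzyloxy)-3-methoxyphenyl]hex-3-en-2-one
Conditions: CH2Cl2, rt, 16 h
Reagents that add atoms: none
Why: Wittig olefination with a stabilised ylide gives the E-enone without the self-condensation that a base-mediated acetone aldol would risk.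

Step 5
Reactants: 7 (3E)-6-[4-(benzyloxy)-3-methoxyphenyl]hex-3-en-2-one; 8 dimethyl malonate
Product: 12 5-{2-[4-(benzyloxy)-3-methoxyphenyl]ethyl}cyclohexane-1,3-dione, via Michael adduct 9 (not isolated), via cyclic keto ester 10 (not isolated), via keto acid 11 (not isolated)
Conditions: NaOMe (1.2 equiv), MeOH, reflux; then 5 M aq. NaOH, reflux; then HCl to pH 1, 70 °C
Reagents that add atoms: none
Why: Intermolecular Michael addition of sodio-malonate to the enone, then intramolecular Claisen (Dieckmann-type) attack of the methyl-ketone enolate on a malonate ester, closes the six-membered ring; saponification and decarboxylation give the symmetric 1,3-dione, in which the transient stereocentres have vanished.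

Step 6
Reactants: 12 5-{2-[4-(benzyloxy)-3-methoxyphenyl]ethyl}cyclohexane-1,3-dione
Product: 13 5-{2-[4-(benzyloxy)-3-methoxyphenyl]ethyl}-3-methoxycyclohex-2-en-1-one (racemic)
Conditions: HC(OMe)3 (2 equiv), p-TsOH·H2O (3 mol %), MeOH, rt
Reagents that add atoms: trimethyl orthoformate, COC(OC)OC
Why: Acid-catalysed vinylogous esterification of the symmetric dione can give only one enol ether; this single operation fixes the later OMe/OH pattern of ring A.

Step 7
Reactants: 14 1-(bromomethyl)-3,5-dimethoxybenzene; 15 triethyl phosphite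
Product: 16 diethyl [(3,5-dimethoxyphenyl)methyl]phosphonate
Conditions: neat, 130 °C, EtBr distilled off
Reagents that add atoms: none
Why: Michaelis–Arbuzov reaction of a reactive benzylic bromide is clean and needs no purification beyond removal of volatiles.

Step 8
Reactants: 16 diethyl [(3,5-dimethoxyphenyl)methyl]phosphonate; 17 4-(benzyloxy)-3-methoxybenzaldehyde
Product: 18 1-(benzyloxy)-4-[(E)-2-(3,5-dimethoxyphenyl)ethenyl]-2-methoxybenzene
Conditions: KOt-Bu (1.2 equiv) added to 16 and 17 in THF, 0 °C to rt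
Reagents that add atoms: none
Why: Horner–Wadsworth–Emmons olefination of a non-enolisable aldehyde gives the E-stilbene; the benzyl group keeps the aldehyde electrophilic, which a free para-phenoxide would not.

Step 9
Reactants: 18 1-(benzyloxy)-4-[(E)-2-(3,5-dimethoxyphenyl)ethenyl]-2-methoxybenzene
Product: 19 4-[2-(3,5-dimethoxyphenyl)ethyl]-2-methoxyphenol
Conditions: H2 (1 atm), palladium on carbon (Pd/C, 10 wt %), EtOAc/MeOH, rt
Reagents that add atoms: none
Why: Catalytic hydrogenation saturates the stilbene and hydrogenolyses the benzyl ether in one operation, which removes the one group that would not tolerate the lithiation and BCl3 steps that follow.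

Step 10
Reactants: 19 4-[2-(3,5-dimethoxyphenyl)ethyl]-2-methoxyphenol
Product: 21 4-[2-(4-hydroxy-3-methoxyphenyl)ethyl]-2,6-dimethoxybenzaldehyde, via dilithio species 20 (not isolated)
Conditions: n-BuLi (2.4 equiv), THF, 0 °C to rt; then DMF (3 equiv), 0 °C to rt; 1 M HCl work-up
Reagents that add atoms: N,N-dimethylformamide, CN(C)C=O
Why: The first equivalent of n-BuLi forms the lithium phenoxide, which shuts down metalation of that ring; the second removes the C–H flanked by two methoxy groups (cooperative directed ortho-metalation), and DMF formylates the aryllithium.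

Step 11
Reactants: 21 4-[2-(4-hydroxy-3-methoxyphenyl)ethyl]-2,6-dimethoxybenzaldehyde
Product: 22 2-hydroxy-4-[2-(4-hydroxy-3-methoxyphenyl)ethyl]-6-methoxybenzaldehyde
Conditions: BCl3 (2.5 equiv, 1 M in CH2Cl2), CH2Cl2, −78 to 0 °C; then ice-water
Reagents that add atoms: none
Why: Chelation-controlled Lewis-acid demethylation: boron bridges the aldehyde oxygen and one ortho-methoxy group, so only that methyl ether is cleaved (the two ortho groups are equivalent), and the resulting six-membered boron chelate protects the second one.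

Step 12
Reactants: 22 2-hydroxy-4-[2-(4-hydroxy-3-methoxyphenyl)ethyl]-6-methoxybenzaldehyde
Product: 23 2-(benzyloxy)-4-{2-[4-(benzyloxy)-3-methoxyphenyl]ethyl}-6-methoxybenzaldehyde
Conditions: BnBr (2.5 equiv), K2CO3, DMF, 60 °C
Reagents that add atoms: benzyl bromide, BrCc1ccccc1
Why: Double Williamson etherification protects both phenols, including the hydrogen-bonded one (hence the warming), so the aldehyde can meet a lithium enolate.

Step 13
Reactants: 13 5-{2-[4-(benzyloxy)-3-methoxyphenyl]ethyl}-3-methoxycyclohex-2-en-1-one; 23 2-(benzyloxy)-4-{2-[4-(benzyloxy)-3-methoxyphenyl]ethyl}-6-methoxybenzaldehyde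
Product: 25 6-{[2-(benzyloxy)-4-{2-[4-(benzyloxy)-3-methoxyphenyl]ethyl}-6-methoxyphenyl](hydroxy)methyl}-5-{2-[4-(benzyloxy)-3-methoxyphenyl]ethyl}-3-methoxycyclohex-2-en-1-one (racemic diastereomer mixture), via lithium enolate 24 (not isolated)
Conditions: LiN(i-Pr)2 (LDA, 1.15 equiv), THF, −78 °C; then 23 in THF, −78 °C; AcOH quench at −78 °C
Reagents that add atoms: none
Why: Kinetic deprotonation of the vinylogous ester gives the cross-conjugated α′ (C6) enolate (Stork–Danheiser regiochemistry), which adds to the non-enolisable aldehyde in a crossed intermolecular aldol addition; the three stereocentres form without control and are all erased in steps 14 and 15.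

Step 14
Reactants: 25 the aldol adduct
Product: 27 (6E)-6-{[2-(benzyloxy)-4-{2-[4-(benzyloxy)-3-methoxyphenyl]ethyl}-6-methoxyphenyl]methylidene}-5-{2-[4-(benzyloxy)-3-methoxyphenyl]ethyl}-3-methoxycyclohex-2-en-1-one (racemic), via mesylate 26 (not isolated)
Conditions: MsCl (1.5 equiv), Et3N (3 equiv), CH2Cl2, 0 °C; then DBU (3 equiv), rt
Reagents that add atoms: none
Why: Mesylation and E1cB elimination complete the aldol condensation; the doubly ortho-alkoxylated benzylic mesylate leaves readily and the conjugated E-arylidene enone is expected as the major isomer, its geometry being irrelevant to the next step.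

Step 15
Reactants: 27 the arylidene enone
Product: 28 2-{[2-(benzyloxy)-4-{2-[4-(benzyloxy)-3-methoxyphenyl]ethyl}-6-methoxyphenyl]methyl}-3-{2-[4-(benzyloxy)-3-methoxyphenyl]ethyl}-5-methoxyphenol
Conditions: RhCl3·3H2O (10 mol %), MeOH/THF (3:1), 65 °C
Reagents that add atoms: none
Why: A rhodium hydride moves the exocyclic C=C into the ring (Grieco-type exo-to-endo isomerisation) and the resulting cyclohexa-2,5-dienone tautomerises irreversibly to the phenol (alicyclic-to-aromatic isomerisation), which erases the last stereocentre; methanol as solvent makes any alkoxy exchange at the enol ether degenerate.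

Step 16
Reactants: 28 the tris-benzyl ether
Product: 29 2-({2-hydroxy-4-[2-(4-hydroxy-3-methoxyphenyl)ethyl]-6-methoxyphenyl}methyl)-3-[2-(4-hydroxy-3-methoxyphenyl)ethyl]-5-methoxyphenol (CNP0079001.0)
Conditions: H2 (1 atm), palladium on carbon (Pd/C, 10 wt %), EtOAc/MeOH, rt
Reagents that add atoms: none
Why: Hydrogenolysis removes all three aryl benzyl ethers at once, while the diarylmethane bridge and the methyl ethers are inert under these mild conditions.

**Compound list**

1 | eugenol, 2-methoxy-4-(prop-2-en-1-yl)phenol | C=CCc1ccc(O)c(OC)c1 | starting material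
2 | 1-(benzyloxy)-2-methoxy-4-(prop-2-en-1-yl)benzene | C=CCc1ccc(OCc2ccccc2)c(OC)c1 | intermediate
3 | 9-{3-[4-(benzyloxy)-3-methoxyphenyl]propyl}-9-borabicyclo[3.3.1]nonane | COc1cc(CCCB2C3CCCC2CCC3)ccc1OCc1ccccc1 | intermediate
4 | 3-[4-(benzyloxy)-3-methoxyphenyl]propan-1-ol | OCCCc1ccc(OCc2ccccc2)c(OC)c1 | intermediate
5 | 3-[4-(benzyloxy)-3-methoxyphenyl]propanal | O=CCCc1ccc(OCc2ccccc2)c(OC)c1 | intermediate
6 | 1-(triphenyl-λ5-phosphanylidene)propan-2-one | CC(=O)C=P(c1ccccc1)(c1ccccc1)c1ccccc1 | starting material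
7 | (3E)-6-[4-(benzyloxy)-3-methoxyphenyl]hex-3-en-2-one | CC(=O)/C=C/CCc1ccc(OCc2ccccc2)c(OC)c1 | intermediate
8 | dimethyl malonate | COC(=O)CC(=O)OC | starting material
9 | dimethyl 2-{1-[4-(benzyloxy)-3-methoxyphenyl]-5-oxohexan-3-yl}propanedioate (racemic) | CC(=O)CC(CCc1ccc(OCc2ccccc2)c(OC)c1)C(C(=O)OC)C(=O)OC | intermediate
10 | methyl 6-{2-[4-(benzyloxy)-3-methoxyphenyl]ethyl}-2,4-dioxocyclohexane-1-carboxylate (racemic, present as its sodium enolate) | COC(=O)C1C(=O)CC(=O)CC1CCc1ccc(OCc2ccccc2)c(OC)c1 | intermediate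
11 | 6-{2-[4-(benzyloxy)-3-methoxyphenyl]ethyl}-2,4-dioxocyclohexane-1-carboxylic acid (racemic) | OC(=O)C1C(=O)CC(=O)CC1CCc1ccc(OCc2ccccc2)c(OC)c1 | intermediate
12 | 5-{2-[4-(benzyloxy)-3-methoxyphenyl]ethyl}cyclohexane-1,3-dione | O=C1CC(=O)CC(CCc2ccc(OCc3ccccc3)c(OC)c2)C1 | intermediate
13 | 5-{2-[4-(benzyloxy)-3-methoxyphenyl]ethyl}-3-methoxycyclohex-2-en-1-one (racemic) | COC1=CC(=O)CC(CCc2ccc(OCc3ccccc3)c(OC)c2)C1 | intermediate
14 | 1-(bromomethyl)-3,5-dimethoxybenzene | COc1cc(CBr)cc(OC)c1 | starting material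
15 | triethyl phosphite | CCOP(OCC)OCC | starting material
16 | diethyl [(3,5-dimethoxyphenyl)methyl]phosphonate | CCOP(=O)(Cc1cc(OC)cc(OC)c1)OCC | intermediate
17 | 4-(benzyloxy)-3-methoxybenzaldehyde | COc1cc(C=O)ccc1OCc1ccccc1 | starting material
18 | 1-(benzyloxy)-4-[(E)-2-(3,5-dimethoxyphenyl)ethenyl]-2-methoxybenzene | COc1cc(/C=C/c2ccc(OCc3ccccc3)c(OC)c2)cc(OC)c1 | intermediate
19 | 4-[2-(3,5-dimethoxyphenyl)ethyl]-2-methoxyphenol | COc1cc(CCc2ccc(O)c(OC)c2)cc(OC)c1 | intermediate
20 | lithium 4-[2-(4-lithio-3,5-dimethoxyphenyl)ethyl]-2-methoxyphenolate | [Li]c1c(OC)cc(CCc2ccc(O[Li])c(OC)c2)cc1OC | intermediate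
21 | 4-[2-(4-hydroxy-3-methoxyphenyl)ethyl]-2,6-dimethoxybenzaldehyde | COc1cc(CCc2ccc(O)c(OC)c2)cc(OC)c1C=O | intermediate
22 | 2-hydroxy-4-[2-(4-hydroxy-3-methoxyphenyl)ethyl]-6-methoxybenzaldehyde | COc1cc(CCc2ccc(O)c(OC)c2)cc(O)c1C=O | intermediate
23 | 2-(benzyloxy)-4-{2-[4-(benzyloxy)-3-methoxyphenyl]ethyl}-6-methoxybenzaldehyde | COc1cc(CCc2ccc(OCc3ccccc3)c(OC)c2)cc(OCc2ccccc2)c1C=O | intermediate
24 | lithium 3-{2-[4-(benzyloxy)-3-methoxyphenyl]ethyl}-5-methoxycyclohexa-1,5-dien-1-olate (kinetic α′-enolate of 13, racemic) | [Li]OC1=CC(CCc2ccc(OCc3ccccc3)c(OC)c2)CC(OC)=C1 | intermediate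
25 | 6-{[2-(benzyloxy)-4-{2-[4-(benzyloxy)-3-methoxyphenyl]ethyl}-6-methoxyphenyl](hydroxy)methyl}-5-{2-[4-(benzyloxy)-3-methoxyphenyl]ethyl}-3-methoxycyclohex-2-en-1-one (racemic diastereomer mixture) | COC1=CC(=O)C(C(O)c2c(OC)cc(CCc3ccc(OCc4ccccc4)c(OC)c3)cc2OCc2ccccc2)C(CCc2ccc(OCc3ccccc3)c(OC)c2)C1 | intermediate
26 | methanesulfonate of 25 (racemic diastereomer mixture) | COC1=CC(=O)C(C(OS(C)(=O)=O)c2c(OC)cc(CCc3ccc(OCc4ccccc4)c(OC)c3)cc2OCc2ccccc2)C(CCc2ccc(OCc3ccccc3)c(OC)c2)C1 | intermediate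
27 | (6E)-6-{[2-(benzyloxy)-4-{2-[4-(benzyloxy)-3-methoxyphenyl]ethyl}-6-methoxyphenyl]methylidene}-5-{2-[4-(benzyloxy)-3-methoxyphenyl]ethyl}-3-methoxycyclohex-2-en-1-one (racemic) | COC1=CC(=O)/C(=C/c2c(OC)cc(CCc3ccc(OCc4ccccc4)c(OC)c3)cc2OCc2ccccc2)C(CCc2ccc(OCc3ccccc3)c(OC)c2)C1 | intermediate
28 | 2-{[2-(benzyloxy)-4-{2-[4-(benzyloxy)-3-methoxyphenyl]ethyl}-6-methoxyphenyl]methyl}-3-{2-[4-(benzyloxy)-3-methoxyphenyl]ethyl}-5-methoxyphenol | COc1cc(O)c(Cc2c(OCc3ccccc3)cc(CCc3ccc(OCc4ccccc4)c(OC)c3)cc2OC)c(CCc2ccc(OCc3ccccc3)c(OC)c2)c1 | intermediate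
29 | 2-({2-hydroxy-4-[2-(4-hydroxy-3-methoxyphenyl)ethyl]-6-methoxyphenyl}methyl)-3-[2-(4-hydroxy-3-methoxyphenyl)ethyl]-5-methoxyphenol (achiral) | COc1cc(O)c(Cc2c(O)cc(CCc3ccc(O)c(OC)c3)cc2OC)c(CCc2ccc(O)c(OC)c2)c1 | target

**Step count and risks**

Total steps: 16. Longest linear sequence: 10 steps (1–6, then 13–16); the other branch (7–12, then 13–16) is equally long.

Most likely to fail, first: step 15. The exo-to-endo isomerisation has to act on a hindered, tetrasubstituted arylidene. The fallback sets out from 25 and comes back at 28, and avoids any exocyclic alkene. Dess–Martin periodinane oxidises the carbinol to the β-diketone 6-[2-(benzyloxy)-4-{2-[4-(benzyloxy)-3-methoxyphenyl]ethyl}-6-methoxybenzoyl]-5-{2-[4-(benzyloxy)-3-methoxyphenyl]ethyl}-3-methoxycyclohex-2-en-1-one F7. PhSeCl/pyridine gives the 6-(phenylselanyl) diketone F8. H2O2 then triggers selenoxide syn-elimination, which can only go into the ring (the aroyl carbon has no hydrogen), and tautomerisation gives the benzophenone [2-(benzyloxy)-4-{2-[4-(benzyloxy)-3-methoxyphenyl]ethyl}-6-methoxyphenyl](2-{2-[4-(benzyloxy)-3-methoxyphenyl]ethyl}-6-hydroxy-4-methoxyphenyl)methanone F9. LiAlH4 in THF reduces it to the benzhydrol F10, and ionic deoxygenation with Et3SiH/CF3CO2H at 0 °C gives 28.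

Second: step 13. Both partners are hindered, and the lithium aldolate can revert. The fallback sets out from 13 (with 23) and comes back at 25. LDA and Me3SiCl convert 13 into the silyl dienol ether {[3-{2-[4-(benzyloxy)-3-methoxyphenyl]ethyl}-5-methoxycyclohexa-1,5-dien-1-yl]oxy}trimethylsilane F6. F6 is then added to 23 under BF3·OEt2 in CH2Cl2 at −78 °C (Mukaiyama aldol). Here the Lewis acid activates the electron-rich aldehyde and the addition is not reversible; any product that has already lost water is simply 27.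

Third: step 10. The dianion may metalate incompletely or be poorly soluble. The fallback sets out from 15 and 17 and comes back at 22; it places the formyl carbon by halogen–lithium exchange instead. Commercial (4-bromo-3,5-dimethoxyphenyl)methanol is converted with PBr3 into 2-bromo-5-(bromomethyl)-1,3-dimethoxybenzene F1. Arbuzov reaction with 15 gives diethyl [(4-bromo-3,5-dimethoxyphenyl)methyl]phosphonate F2. HWE reaction with 17 (KOt-Bu, THF) gives 1-(benzyloxy)-4-[(E)-2-(4-bromo-3,5-dimethoxyphenyl)ethenyl]-2-methoxybenzene F3. Diimide reduction (TsNHNH2, NaOAc, THF/H2O, reflux) spares the C–Br bond and the benzyl ether and gives 1-(benzyloxy)-4-[2-(4-bromo-3,5-dimethoxyphenyl)ethyl]-2-methoxybenzene F4. Exchange with n-BuLi at −78 °C and DMF quench give 4-{2-[4-(benzyloxy)-3-methoxyphenyl]ethyl}-2,6-dimethoxybenzaldehyde F5. BCl3 with pentamethylbenzene (CH2Cl2, −78 to 0 °C) then removes the benzyl group and one ortho-methyl group together to give 22.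

**Further compounds**

F1 | step 10 | 2-bromo-5-(bromomethyl)-1,3-dimethoxybenzene | COc1cc(CBr)cc(OC)c1Br
F2 | step 10 | diethyl [(4-bromo-3,5-dimethoxyphenyl)methyl]phosphonate | CCOP(=O)(Cc1cc(OC)c(Br)c(OC)c1)OCC
F3 | step 10 | 1-(benzyloxy)-4-[(E)-2-(4-bromo-3,5-dimethoxyphenyl)ethenyl]-2-methoxybenzene | COc1cc(/C=C/c2ccc(OCc3ccccc3)c(OC)c2)cc(OC)c1Br
F4 | step 10 | 1-(benzyloxy)-4-[2-(4-bromo-3,5-dimethoxyphenyl)ethyl]-2-methoxybenzene | COc1cc(CCc2ccc(OCc3ccccc3)c(OC)c2)cc(OC)c1Br
F5 | step 10 | 4-{2-[4-(benzyloxy)-3-methoxyphenyl]ethyl}-2,6-dimethoxybenzaldehyde | COc1cc(CCc2ccc(OCc3ccccc3)c(OC)c2)cc(OC)c1C=O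
F6 | step 13 | {[3-{2-[4-(benzyloxy)-3-methoxyphenyl]ethyl}-5-methoxycyclohexa-1,5-dien-1-yl]oxy}trimethylsilane (racemic) | C[Si](C)(C)OC1=CC(CCc2ccc(OCc3ccccc3)c(OC)c2)CC(OC)=C1
F7 | step 15 | 6-[2-(benzyloxy)-4-{2-[4-(benzyloxy)-3-methoxyphenyl]ethyl}-6-methoxybenzoyl]-5-{2-[4-(benzyloxy)-3-methoxyphenyl]ethyl}-3-methoxycyclohex-2-en-1-one (racemic) | COC1=CC(=O)C(C(=O)c2c(OC)cc(CCc3ccc(OCc4ccccc4)c(OC)c3)cc2OCc2ccccc2)C(CCc2ccc(OCc3ccccc3)c(OC)c2)C1
F8 | step 15 | 6-(phenylselanyl) derivative of F7 (racemic) | COC1=CC(=O)C([Se]c2ccccc2)(C(=O)c2c(OC)cc(CCc3ccc(OCc4ccccc4)c(OC)c3)cc2OCc2ccccc2)C(CCc2ccc(OCc3ccccc3)c(OC)c2)C1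
F9 | step 15 | [2-(benzyloxy)-4-{2-[4-(benzyloxy)-3-methoxyphenyl]ethyl}-6-methoxyphenyl](2-{2-[4-(benzyloxy)-3-methoxyphenyl]ethyl}-6-hydroxy-4-methoxyphenyl)methanone | COc1cc(O)c(C(=O)c2c(OCc3ccccc3)cc(CCc3ccc(OCc4ccccc4)c(OC)c3)cc2OC)c(CCc2ccc(OCc3ccccc3)c(OC)c2)c1
F10 | step 15 | [2-(benzyloxy)-4-{2-[4-(benzyloxy)-3-methoxyphenyl]ethyl}-6-methoxyphenyl](2-{2-[4-(benzyloxy)-3-methoxyphenyl]ethyl}-6-hydroxy-4-methoxyphenyl)methanol (racemic) | COc1cc(O)c(C(O)c2c(OCc3ccccc3)cc(CCc3ccc(OCc4ccccc4)c(OC)c3)cc2OC)c(CCc2ccc(OCc3ccccc3)c(OC)c2)c1
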